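**Plan**

1. Labels: ring B = C1(H2)–C2(HBr)–C3(Me)(OH)–C4–C5–C6(H); C7 = exocyclic carbinol carbon; C8=C9 = the E-alkene; ring A = C10–C15 (C11 carries the methylidene, C14 the bromine, C15 the gem-dimethyl group).
2. Cuts: C8=C9 (Julia–Kocienski union of ring A sulfone 34 with ring B aldehyde 21); in ring B the C1–C6 bond, after taking C2–Br/C3–OH back to a C2=C3 alkene; in ring A the C10–C15 bond (bromonium/allylsilane cyclization).
3. Enabling feature: in ring B the C1–C6 bond lies anti to the vicinal exocyclic C7–O bond and C1 is allylic to C2=C3. This is the imprint of a C1 allyl carbanion opening a C6–C7 epoxide in the 6-exo mode.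
4. Forward: nerol → (Z)-allyl sulfone carrying a (Z)-allylic alcohol → Sharpless epoxide → ring B closure → desulfonylation → diaxial diol → syn-bromohydrin → aldehyde 21. Ring A is made from an allylsilane ester by Shi epoxidation, bromide opening and bromonium cyclization; then union and desilylation.
5. Stereochemistry: C6 and C7 come from one Sharpless epoxidation (C6 inverted in the ring closure). C3 and C2 are relayed from C6 by diaxial epoxide hydrolysis and SN2 bromide displacement. C14 comes from a Shi epoxide (inverted by bromide), C10 from the chair cyclization, and the E-alkene from the Julia–Kocienski step.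

Key step: step 8

Remark: the configuration at the sulfonyl-bearing ring carbon of 12 and 13 and at the epoxide carbons of 15 is left open in the SMILES, because both elements are erased in steps 10 and 11.

**Ring B branch (steps 1–16)**

Step 1
Reactants: 1 nerol, (2Z)-3,7-dimethylocta-2,6-dien-1-ol
Product: 2 neryl bromide, (2Z)-1-bromo-3,7-dimethylocta-2,6-diene
Conditions: PBr3 (0.4 equiv), Et2O, −10 °C
Reagents that add atoms: phosphorus tribromide, BrP(Br)Br
Why: Bromination of a primary allylic alcohol with PBr3 at low temperature (SN2-type substitution) should keep the primary position and the (Z)-C2=C3 geometry.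

Step 2
Reactants: 2 neryl bromide
Product: 3 neryl phenyl sulfone, {[(2Z)-3,7-dimethylocta-2,6-dien-1-yl]sulfonyl}benzene
Conditions: PhSO2Na, DMF, 0 °C → rt
Reagents that add atoms: sodium benzenesulfinate, [Na+].[O-]S(=O)c1ccccc1
Why: S-alkylation of the sulfinate by the primary allylic bromide (SN2) should give the allyl sulfone, whose CH2 is C1 of ring B, without allylic transposition.

Step 3
Reactants: 3 neryl phenyl sulfone
Product: 5 (4Z)-4-methyl-6-(phenylsulfonyl)hex-4-enal, via epoxy sulfone 4 (not isolated)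
Conditions: mCPBA (1.05 equiv), CH2Cl2, 0 °C; then H5IO6, THF–H2O, 0 °C → rt
Reagents that add atoms: 3-chloroperoxybenzoic acid, OOC(=O)c1cccc(Cl)c1; water, O
Why: Prilezhaev epoxidation should select the electron-rich terminal alkene over the one deactivated by the allylic sulfonyl group, and periodic acid cleavage of the epoxide (through the diol) unveils the C6 aldehyde.

Step 4
Reactants: 5 (4Z)-4-methyl-6-(phenylsulfonyl)hex-4-enal; 6 ethyl 2-[bis(2,2,2-trifluoroethoxy)phosphoryl]propanoate
Product: 7 ethyl (2Z,6Z)-2,6-dimethyl-8-(phenylsulfonyl)octa-2,6-dienoate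
Conditions: KN(SiMe3)2, 18-crown-6, THF, −78 °C
Reagents that add atoms: none
Why: Still–Gennari olefination with the α-methyl trifluoroethyl phosphonate should give the (Z)-trisubstituted enoate, which places C8 cis to C5 as the later anti opening of the C6–C7 epoxide requires.

Step 5
Reactants: 7 ethyl (2Z,6Z)-2,6-dimethyl-8-(phenylsulfonyl)octa-2,6-dienoate
Product: 8 (2Z,6Z)-2,6-dimethyl-8-(phenylsulfonyl)octa-2,6-dien-1-ol
Conditions: iBu2AlH (2.2 equiv), CH2Cl2, −78 °C
Reagents that add atoms: none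
Why: 1,2-Reduction of the enoate by the aluminium hydride should give the (Z)-allylic alcohol and leave the sulfone and both alkene geometries untouched.

Step 6
Reactants: 8 (2Z,6Z)-2,6-dimethyl-8-(phenylsulfonyl)octa-2,6-dien-1-ol
Product: 9 [(2R,3S)-2-methyl-3-[(3Z)-3-methyl-5-(phenylsulfonyl)pent-3-en-1-yl]oxiran-2-yl]methanol
Conditions: Ti(OiPr)4, D-(−)-diethyl tartrate, t-BuOOH, 4 Å MS, CH2Cl2, −20 °C
Reagents that add atoms: tert-butyl hydroperoxide, CC(C)(C)OO
Why: Sharpless asymmetric epoxidation should act only on the allylic-alcohol alkene, and reagent control by the D-tartrate sets C7 (R) and C6 (S) of the epoxide in one event.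

Step 7
Reactants: 9 epoxy alcohol
Product: 10 tert-butyl{[(2R,3S)-2-methyl-3-[(3Z)-3-methyl-5-(phenylsulfonyl)pent-3-en-1-yl]oxiran-2-yl]methoxy}diphenylsilane
Conditions: TBDPSCl, imidazole, CH2Cl2, 0 °C → rt
Reagents that add atoms: tert-butyl(chloro)diphenylsilane, CC(C)(C)[Si](Cl)(c1ccccc1)c1ccccc1
Why: Silylation under non-basic conditions masks the C8 hydroxyl, so that no alkoxide (Payne rearrangement) can interfere in step 8, and leaves the acidic sulfone CH2 alone.

Step 8
Reactants: 10 silyl-protected epoxy sulfone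
Product: 12 (2S)-1-[(tert-butyldiphenylsilyl)oxy]-2-[(1R)-4-methyl-2-(phenylsulfonyl)cyclohex-3-en-1-yl]propan-2-ol, via lithiated sulfone 11 (not isolated)
Conditions: LiN(iPr)2 (1.1 equiv), THF, −78 → 0 °C; then H2O
Reagents that add atoms: none
Why: LiN(iPr)2 removes the doubly activated (allylic, α-sulfonyl) proton at C1, and the carbanion 11 attacks the epoxide carbon C6 from the face opposite to the C6–O bond while the oxygen stays on C7 (intramolecular SN2 opening of the epoxide). The closest known reaction type is the cycloalkylation of epoxy sulfones and epoxy nitriles by their α-carbanions. Ring B closes in the 6-exo-tet mode, with the fully substituted C7 left outside the new ring. C6 is set by clean inversion and C7 is carried over unchanged, so both centres derive from the single epoxide of step 6; the new centre at the sulfonyl-bearing C1 is of no consequence. The step needs attack at C6 and not at C7, and through the α- and not the γ-terminus of the allyl anion: attack at the quaternary C7 would be a 7-endo closure, γ-attack would give a four-membered ring, and the (Z)-geometry of the nerol-derived C2=C3 bond holds C1 within reach of C6.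

Step 9
Reactants: 12 hydroxy sulfone
Product: 13 tert-butyl{[(2S)-2-[(1R)-4-methyl-2-(phenylsulfonyl)cyclohex-3-en-1-yl]-2-[(triethylsilyl)oxy]propyl]oxy}diphenylsilane
Conditions: Et3SiOTf, 2,6-lutidine, CH2Cl2, −78 → 0 °C
Reagents that add atoms: triethylsilyl trifluoromethanesulfonate, CC[Si](CC)(CC)OS(=O)(=O)C(F)(F)F
Why: Silylation of the hindered tertiary C7 hydroxyl with the silyl triflate should be clean and keeps this oxygen from adding across ring B in step 11.

Step 10
Reactants: 13 silylated sulfone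
Product: 14 tert-butyl{[(2S)-2-[(1S)-4-methylcyclohex-3-en-1-yl]-2-[(triethylsilyl)oxy]propyl]oxy}diphenylsilane
Conditions: PdCl2(dppp) (5 mol %), LiBHEt3, THF, 0 °C
Reagents that add atoms: none
Why: Palladium-catalysed reductive desulfonylation of an allylic sulfone proceeds through a π-allylpalladium hydride, and hydride delivery to the less substituted terminus C1 should retain the trisubstituted C2=C3 alkene.

Step 11
Reactants: 14 ring B alkene
Product: 16 (1R,2R,4S)-4-[(2S)-1-[(tert-butyldiphenylsilyl)oxy]-2-[(triethylsilyl)oxy]propan-2-yl]-1-methylcyclohexane-1,2-diol, via ring B epoxides 15 (not isolated)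
Conditions: mCPBA, CH2Cl2, −10 °C; then HClO4 (3 mol %), THF–H2O, 0 °C
Reagents that add atoms: 3-chloroperoxybenzoic acid, OOC(=O)c1cccc(Cl)c1; water, O
Why: Prilezhaev epoxidation followed by acid-catalysed hydrolysis should be stereoconvergent, because each epoxide opens trans-diaxially (Fürst–Plattner rule), one at C2 and the other at C3, so that C3–OH (cis to the C6 side chain) and C2–OH (trans) are both set by substrate control from C6.

Step 12
Reactants: 16 diol
Product: 17 (1R,2R,5S)-5-[(2S)-1-[(tert-butyldiphenylsilyl)oxy]-2-[(triethylsilyl)oxy]propan-2-yl]-2-hydroxy-2-methylcyclohexyl chloromethanesulfonate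
Conditions: ClCH2SO2Cl, pyridine, CH2Cl2, 0 °C
Reagents that add atoms: chloromethanesulfonyl chloride, ClCS(Cl)(=O)=O
Why: Sulfonylation should take place only at the secondary C2 hydroxyl, the tertiary C3 hydroxyl being too hindered, and installs a leaving group reactive enough for a hindered displacement.

Step 13
Reactants: 17 chloromethanesulfonate
Product: 18 (1R,2S,4S)-2-bromo-4-[(2S)-1-[(tert-butyldiphenylsilyl)oxy]-2-[(triethylsilyl)oxy]propan-2-yl]-1-methylcyclohexan-1-ol
Conditions: LiBr, DMF, 45 °C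
Reagents that add atoms: lithium bromide, [Li+].[Br-]
Why: SN2 displacement of the axial sulfonate by bromide under neutral conditions inverts C2 and turns the trans-diaxial diol pattern into the syn-bromohydrin (Br equatorial, cis to the axial C3–OH and to the C6 side chain).

Step 14
Reactants: 18 bromohydrin
Product: 19 (2S)-2-[(1S,3S,4R)-3-bromo-4-hydroxy-4-methylcyclohexyl]propane-1,2-diol
Conditions: HF·pyridine, pyridine, THF, 0 °C → rt
Reagents that add atoms: none
Why: Fluoride-mediated cleavage of both silyl ethers in a buffered, non-basic medium should leave the syn-bromohydrin untouched.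

Step 15
Reactants: 19 bromo triol
Product: 20 tris(triethylsilyl) ether of 19 (C3–O, C7–O and C8–O silylated)
Conditions: Et3SiOTf (4 equiv), 2,6-lutidine, CH2Cl2, −78 → 0 °C
Reagents that add atoms: triethylsilyl trifluoromethanesulfonate, CC[Si](CC)(CC)OS(=O)(=O)C(F)(F)F
Why: Exhaustive silylation with the silyl triflate should cover the primary and both tertiary hydroxyls and protects C3–OH and C7–OH for the basic olefination.

Step 16
Reactants: 20 tris(triethylsilyl) ether
Product: 21 (2S)-2-[(1S,3S,4R)-3-bromo-4-methyl-4-[(triethylsilyl)oxy]cyclohexyl]-2-[(triethylsilyl)oxy]propanal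
Conditions: (COCl)2, DMSO, CH2Cl2, −78 → −30 °C; then Et3N, −78 °C → rt
Reagents that add atoms: none
Why: Under Swern conditions a primary triethylsilyl ether is cleaved and oxidised directly to the aldehyde while tertiary silyl ethers survive, and the aldehyde formed has no α-hydrogen, so C7 cannot epimerise.

**Ring A branch (steps 17–26)**

Step 17
Reactants: 22 ethyl acetoacetate; 23 prenyl bromide (1-bromo-3-methylbut-2-ene)
Product: 24 ethyl 7-methyl-3-oxooct-6-enoate
Conditions: NaH, THF, 0 °C; n-BuLi, 0 °C; then 23; aq. HCl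
Reagents that add atoms: none
Why: Alkylation of the acetoacetate dianion takes place at the more basic terminal (γ) carbon and should give the chain C9–C15 in one step.

Step 18
Reactants: 24 β-keto ester
Product: 25 ethyl (2Z)-3-[(diethoxyphosphoryl)oxy]-7-methylocta-2,6-dienoate
Conditions: NaH, Et2O, 0 °C; then ClP(O)(OEt)2
Reagents that add atoms: diethyl chlorophosphate, CCOP(=O)(Cl)OCC
Why: O-Phosphorylation of the chelated sodium enolate should give the (Z)-enol phosphate with the phosphate cis to the ester.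

Step 19
Reactants: 25 enol phosphate; 26 (trimethylsilyl)methylmagnesium chloride
Product: 27 ethyl (2Z)-7-methyl-3-[(trimethylsilyl)methyl]octa-2,6-dienoate
Conditions: Ni(acac)2 (5 mol %), THF, 0 °C → rt
Reagents that add atoms: none
Why: Nickel-catalysed Kumada-type coupling of an enol phosphate with the Grignard reagent proceeds with retention of alkene geometry and places the silylmethyl group (the future C11 methylidene) cis to the ester.

Step 20
Reactants: 27 allylsilane ester
Product: 28 ethyl (2Z)-5-[(2R)-3,3-dimethyloxiran-2-yl]-3-[(trimethylsilyl)methyl]pent-2-enoate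
Conditions: 1,2:4,5-di-O-isopropylidene-β-D-erythro-2,3-hexodiulo-2,6-pyranose (30 mol %), Oxone (2KHSO5·KHSO4·K2SO4), K2CO3, MeCN–CH2(OMe)2–aq. buffer (pH 10.5), 0 °C
Reagents that add atoms: potassium peroxymonosulfate, [K+].[O-]S(=O)(=O)OO
Why: Shi epoxidation with the D-fructose-derived ketone should oxidise only the electron-rich trisubstituted alkene (the ester-conjugated one is inert) and sets the (R)-configuration at C14 by catalyst control.

Step 21
Reactants: 28 epoxide
Product: 29 ethyl (2Z,6S)-6-bromo-7-hydroxy-7-methyl-3-[(trimethylsilyl)methyl]oct-2-enoate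
Conditions: Li2NiBr4, THF, 0 °C → rt
Reagents that add atoms: dilithium tetrabromonickelate, [Li+].[Li+].[Ni+2].[Br-].[Br-].[Br-].[Br-]
Why: SN2-type opening of the epoxide by soft bromide at the less substituted carbon C14 proceeds with inversion and gives the (S)-bromide next to the tertiary alcohol.

Step 22
Reactants: 29 bromohydrin
Product: 30 ethyl (2Z,6S)-6-bromo-7-methyl-7-[(trifluoroacetyl)oxy]-3-[(trimethylsilyl)methyl]oct-2-enoate
Conditions: (CF3CO)2O, pyridine, CH2Cl2, 0 °C
Reagents that add atoms: trifluoroacetic anhydride, O=C(OC(=O)C(F)(F)F)C(F)(F)F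
Why: Acylation converts the tertiary hydroxyl into a leaving group that a Lewis acid can ionise, without touching the C14 stereocentre.

Step 23
Reactants: 30 bromo trifluoroacetate
Product: 31 ethyl (1R,3S)-3-bromo-2,2-dimethyl-6-methylidenecyclohexane-1-carboxylate
Conditions: SnCl4, CH2Cl2 (high dilution), −78 °C
Reagents that add atoms: none
Why: Ionisation of the tertiary ester with participation of the neighbouring bromine gives a single-enantiomer bromonium ion, which C10 of the allylsilane opens at C15 through a chair transition state (bromonium-initiated cation–olefin cyclization with allylsilane termination), so that C10 is set cis to C14–Br by substrate control and loss of the silyl group fixes the exocyclic C11 methylidene.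

Step 24
Reactants: 31 bromo ester
Product: 32 [(1R,3S)-3-bromo-2,2-dimethyl-6-methylidenecyclohexyl]methanol
Conditions: iBu2AlH (2.5 equiv), CH2Cl2, −78 → 0 °C
Reagents that add atoms: none
Why: Ester reduction by the aluminium hydride under non-basic conditions should spare the hindered secondary bromide and avoid epimerisation or conjugation at C10.

Step 25
Reactants: 32 alcohol
Product: 33 5-({[(1R,3S)-3-bromo-2,2-dimethyl-6-methylidenecyclohexyl]methyl}sulfanyl)-1-phenyl-1H-tetrazole
Conditions: 1-phenyl-1H-tetrazole-5-thiol, PPh3, DIAD, THF, 0 °C → rt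
Reagents that add atoms: 1-phenyl-1H-tetrazole-5-thiol, Sc1nnnn1-c1ccccc1
Why: Mitsunobu thioetherification of the primary alcohol installs the heteroaryl sulfide at C9 without touching either stereocentre.

Step 26
Reactants: 33 sulfide
Product: 34 5-({[(1R,3S)-3-bromo-2,2-dimethyl-6-methylidenecyclohexyl]methyl}sulfonyl)-1-phenyl-1H-tetrazole
Conditions: (NH4)6Mo7O24·4H2O (10 mol %), H2O2 (30 % aq.), EtOH, 0 °C → rt
Reagents that add atoms: hydrogen peroxide, OO
Why: Molybdate-catalysed oxidation of the sulfide to the sulfone with hydrogen peroxide should leave the unactivated 1,1-disubstituted alkene untouched.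

**Union and end game**

Step 27
Reactants: 34 ring A sulfone; 21 ring B aldehyde
Product: 35 bis(triethylsilyl) ether of the target (C3–O and C7–O silylated)
Conditions: KN(SiMe3)2 added to 34 + 21, DME, −60 °C → rt
Reagents that add atoms: none
Why: Julia–Kocienski olefination (addition of the sulfonyl carbanion to the non-enolisable aldehyde, Smiles rearrangement, loss of SO2 and the tetrazolone) should give the (E)-C8=C9 alkene, the anti addition being favoured between two branched partners, and touches no stereocentre.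

Step 28
Reactants: 35 bis(triethylsilyl) ether
Product: 36 target, (1R,2S,4S)-2-bromo-4-[(2S,3E)-4-[(1R,3S)-3-bromo-2,2-dimethyl-6-methylidenecyclohexyl]-2-hydroxybut-3-en-2-yl]-1-methylcyclohexan-1-ol
Conditions: HF·pyridine, pyridine, THF, 0 °C → rt
Reagents that add atoms: none
Why: Buffered fluoride cleavage of the two tertiary silyl ethers should free C3–OH and the allylic C7–OH without ionising the tertiary allylic alcohol or disturbing the bromides.

**Compound list**

1 | nerol, (2Z)-3,7-dimethylocta-2,6-dien-1-ol | CC(C)=CCC/C(C)=C\CO | starting material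
2 | neryl bromide, (2Z)-1-bromo-3,7-dimethylocta-2,6-diene | CC(C)=CCC/C(C)=C\CBr | intermediate
3 | neryl phenyl sulfone, {[(2Z)-3,7-dimethylocta-2,6-dien-1-yl]sulfonyl}benzene | CC(C)=CCC/C(C)=C\CS(=O)(=O)c1ccccc1 | intermediate
4 | epoxy sulfone, racemic 2,2-dimethyl-3-[(3Z)-3-methyl-5-(phenylsulfonyl)pent-3-en-1-yl]oxirane | CC1(C)OC1CC/C(C)=C\CS(=O)(=O)c1ccccc1 | intermediate (not isolated)
5 | (4Z)-4-methyl-6-(phenylsulfonyl)hex-4-enal | O=CCC/C(C)=C\CS(=O)(=O)c1ccccc1 | intermediate
6 | ethyl 2-[bis(2,2,2-trifluoroethoxy)phosphoryl]propanoate | CCOC(=O)C(C)P(=O)(OCC(F)(F)F)OCC(F)(F)F | starting material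
7 | ethyl (2Z,6Z)-2,6-dimethyl-8-(phenylsulfonyl)octa-2,6-dienoate | CCOC(=O)/C(C)=C\CC/C(C)=C\CS(=O)(=O)c1ccccc1 | intermediate
8 | (2Z,6Z)-2,6-dimethyl-8-(phenylsulfonyl)octa-2,6-dien-1-ol | OC/C(C)=C\CC/C(C)=C\CS(=O)(=O)c1ccccc1 | intermediate
9 | [(2R,3S)-2-methyl-3-[(3Z)-3-methyl-5-(phenylsulfonyl)pent-3-en-1-yl]oxiran-2-yl]methanol | OC[C@@]1(C)O[C@H]1CC/C(C)=C\CS(=O)(=O)c1ccccc1 | intermediate
10 | tert-butyl{[(2R,3S)-2-methyl-3-[(3Z)-3-methyl-5-(phenylsulfonyl)pent-3-en-1-yl]oxiran-2-yl]methoxy}diphenylsilane | CC(C)(C)[Si](OC[C@@]1(C)O[C@H]1CC/C(C)=C\CS(=O)(=O)c1ccccc1)(c1ccccc1)c1ccccc1 | intermediate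
11 | lithiated sulfone, 10 deprotonated at the CH2 next to sulfur, lithium salt | CC(C)(C)[Si](OC[C@@]1(C)O[C@H]1CC/C(C)=C\[CH-]S(=O)(=O)c1ccccc1)(c1ccccc1)c1ccccc1.[Li+] | intermediate (not isolated)
12 | (2S)-1-[(tert-butyldiphenylsilyl)oxy]-2-[(1R)-4-methyl-2-(phenylsulfonyl)cyclohex-3-en-1-yl]propan-2-ol, sulfonyl-bearing carbon of open configuration | CC(C)(C)[Si](OC[C@@](C)(O)[C@H]1CCC(C)=CC1S(=O)(=O)c1ccccc1)(c1ccccc1)c1ccccc1 | intermediate
13 | tert-butyl{[(2S)-2-[(1R)-4-methyl-2-(phenylsulfonyl)cyclohex-3-en-1-yl]-2-[(triethylsilyl)oxy]propyl]oxy}diphenylsilane | CC(C)(C)[Si](OC[C@@](C)(O[Si](CC)(CC)CC)[C@H]1CCC(C)=CC1S(=O)(=O)c1ccccc1)(c1ccccc1)c1ccccc1 | intermediate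
14 | tert-butyl{[(2S)-2-[(1S)-4-methylcyclohex-3-en-1-yl]-2-[(triethylsilyl)oxy]propyl]oxy}diphenylsilane | CC(C)(C)[Si](OC[C@@](C)(O[Si](CC)(CC)CC)[C@H]1CCC(C)=CC1)(c1ccccc1)c1ccccc1 | intermediate
15 | ring B epoxides, both C2–C3 epoxides of 14 | CC(C)(C)[Si](OC[C@@](C)(O[Si](CC)(CC)CC)[C@H]1CCC2(C)OC2C1)(c1ccccc1)c1ccccc1 | intermediate (not isolated)
16 | (1R,2R,4S)-4-[(2S)-1-[(tert-butyldiphenylsilyl)oxy]-2-[(triethylsilyl)oxy]propan-2-yl]-1-methylcyclohexane-1,2-diol | CC(C)(C)[Si](OC[C@@](C)(O[Si](CC)(CC)CC)[C@H]1CC[C@@](C)(O)[C@H](O)C1)(c1ccccc1)c1ccccc1 | intermediate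
17 | (1R,2R,5S)-5-[(2S)-1-[(tert-butyldiphenylsilyl)oxy]-2-[(triethylsilyl)oxy]propan-2-yl]-2-hydroxy-2-methylcyclohexyl chloromethanesulfonate | CC(C)(C)[Si](OC[C@@](C)(O[Si](CC)(CC)CC)[C@H]1CC[C@@](C)(O)[C@H](OS(=O)(=O)CCl)C1)(c1ccccc1)c1ccccc1 | intermediate
18 | (1R,2S,4S)-2-bromo-4-[(2S)-1-[(tert-butyldiphenylsilyl)oxy]-2-[(triethylsilyl)oxy]propan-2-yl]-1-methylcyclohexan-1-ol | CC(C)(C)[Si](OC[C@@](C)(O[Si](CC)(CC)CC)[C@H]1CC[C@@](C)(O)[C@@H](Br)C1)(c1ccccc1)c1ccccc1 | intermediate
19 | (2S)-2-[(1S,3S,4R)-3-bromo-4-hydroxy-4-methylcyclohexyl]propane-1,2-diol | OC[C@@](C)(O)[C@H]1CC[C@@](C)(O)[C@@H](Br)C1 | intermediate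
20 | tris(triethylsilyl) ether of 19 | CC[Si](CC)(CC)OC[C@@](C)(O[Si](CC)(CC)CC)[C@H]1CC[C@@](C)(O[Si](CC)(CC)CC)[C@@H](Br)C1 | intermediate
21 | (2S)-2-[(1S,3S,4R)-3-bromo-4-methyl-4-[(triethylsilyl)oxy]cyclohexyl]-2-[(triethylsilyl)oxy]propanal | O=C[C@@](C)(O[Si](CC)(CC)CC)[C@H]1CC[C@@](C)(O[Si](CC)(CC)CC)[C@@H](Br)C1 | intermediate
22 | ethyl acetoacetate (ethyl 3-oxobutanoate) | CCOC(=O)CC(C)=O | starting material
23 | prenyl bromide (1-bromo-3-methylbut-2-ene) | CC(C)=CCBr | starting material
24 | ethyl 7-methyl-3-oxooct-6-enoate | CCOC(=O)CC(=O)CCC=C(C)C | intermediate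
25 | ethyl (2Z)-3-[(diethoxyphosphoryl)oxy]-7-methylocta-2,6-dienoate | CCOC(=O)/C=C(\OP(=O)(OCC)OCC)CCC=C(C)C | intermediate
26 | (trimethylsilyl)methylmagnesium chloride | C[Si](C)(C)C[Mg]Cl | starting material
27 | ethyl (2Z)-7-methyl-3-[(trimethylsilyl)methyl]octa-2,6-dienoate | CCOC(=O)/C=C(\C[Si](C)(C)C)CCC=C(C)C | intermediate
28 | ethyl (2Z)-5-[(2R)-3,3-dimethyloxiran-2-yl]-3-[(trimethylsilyl)methyl]pent-2-enoate | CCOC(=O)/C=C(\C[Si](C)(C)C)CC[C@H]1OC1(C)C | intermediate
29 | ethyl (2Z,6S)-6-bromo-7-hydroxy-7-methyl-3-[(trimethylsilyl)methyl]oct-2-enoate | CCOC(=O)/C=C(\C[Si](C)(C)C)CC[C@H](Br)C(C)(C)O | intermediate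
30 | ethyl (2Z,6S)-6-bromo-7-methyl-7-[(trifluoroacetyl)oxy]-3-[(trimethylsilyl)methyl]oct-2-enoate | CCOC(=O)/C=C(\C[Si](C)(C)C)CC[C@H](Br)C(C)(C)OC(=O)C(F)(F)F | intermediate
31 | ethyl (1R,3S)-3-bromo-2,2-dimethyl-6-methylidenecyclohexane-1-carboxylate | C=C1CC[C@H](Br)C(C)(C)[C@@H]1C(=O)OCC | intermediate
32 | [(1R,3S)-3-bromo-2,2-dimethyl-6-methylidenecyclohexyl]methanol | C=C1CC[C@H](Br)C(C)(C)[C@@H]1CO | intermediate
33 | 5-({[(1R,3S)-3-bromo-2,2-dimethyl-6-methylidenecyclohexyl]methyl}sulfanyl)-1-phenyl-1H-tetrazole | C=C1CC[C@H](Br)C(C)(C)[C@@H]1CSc1nnnn1-c1ccccc1 | intermediate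
34 | 5-({[(1R,3S)-3-bromo-2,2-dimethyl-6-methylidenecyclohexyl]methyl}sulfonyl)-1-phenyl-1H-tetrazole | C=C1CC[C@H](Br)C(C)(C)[C@@H]1CS(=O)(=O)c1nnnn1-c1ccccc1 | intermediate
35 | bis(triethylsilyl) ether of the target (C3–O and C7–O) | C=C1CC[C@H](Br)C(C)(C)[C@@H]1/C=C/[C@@](C)(O[Si](CC)(CC)CC)[C@H]1CC[C@@](C)(O[Si](CC)(CC)CC)[C@@H](Br)C1 | intermediate
36 | (1R,2S,4S)-2-bromo-4-[(2S,3E)-4-[(1R,3S)-3-bromo-2,2-dimethyl-6-methylidenecyclohexyl]-2-hydroxybut-3-en-2-yl]-1-methylcyclohexan-1-ol | C=C1CC[C@H](Br)C(C)(C)[C@@H]1/C=C/[C@@](C)(O)[C@H]1CC[C@@](C)(O)[C@@H](Br)C1 | target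

**Step count and risks**

Total step count: 28. Longest linear sequence: 18 steps (steps 1–16, then 27 and 28); the ring A branch (steps 17–26) has 10 steps.

Steps most likely to fail:

1. Step 23 (bromonium cyclization to ring A). The bromonium ion may hand Br+ to a second alkene before ring closure, which erodes the enantiomeric purity, or the cation may lose the silyl group or a proton without cyclizing. The fallback sets out from 27 and gives up the enantiospecific route for a racemic cyclization with resolution. Et2SBr·SbCl5Br in MeNO2 at −25 °C should cyclize 27 directly to racemic ethyl cis-3-bromo-2,2-dimethyl-6-methylidenecyclohexane-1-carboxylate F1. Reduction with iBu2AlH gives racemic cis-(3-bromo-2,2-dimethyl-6-methylidenecyclohexyl)methanol F2. Esterification with (S)-2-methoxy-2-phenylacetic acid (dicyclohexylcarbodiimide, 4-(dimethylamino)pyridine) gives two diastereomeric esters, separable by chromatography: the (S)-2-methoxy-2-phenylacetate of the (1R,3S)-alcohol F3 and the (S)-2-methoxy-2-phenylacetate of the (1S,3R)-alcohol F4. Hydrolysis of F3 (LiOH, THF–H2O, 0 °C) comes back to the route at 32.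

2. Step 13 (bromide displacement at C2). The free axial C3 hydroxyl may close onto C2 to give the epoxide, or E2 elimination may outrun the slow SN2 reaction at a secondary carbon next to a fully substituted one. The fallback sets out from 17 and takes the hydroxyl out of play before the displacement. Me3SiOTf and 2,6-lutidine give the trimethylsilyl ether of 17 F5. Bu4NBr in toluene at 60 °C then displaces the sulfonate with inversion and gives the trimethylsilyl ether of 18 F6. Citric acid in MeOH removes the trimethylsilyl group only and comes back at 18.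

3. Step 8 (ring B closure). The (Z)-allyl anion may isomerise to the (E)-form, which cannot reach C6, or the base may open the epoxide to an allylic alcohol before the ring closes. The fallback makes the C1–C6 bond intermolecularly and closes ring B at C2=C3 by metathesis. It sets out from phosphonate 6 and comes back at 14.
   - Still–Gennari olefination of 6 with commercial 4-methylpent-4-enal F7 gives ethyl (2Z)-2,6-dimethylhepta-2,6-dienoate F8.
   - iBu2AlH gives (2Z)-2,6-dimethylhepta-2,6-dien-1-ol F9.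
   - Sharpless epoxidation as in step 6 gives [(2R,3S)-2-methyl-3-(3-methylbut-3-en-1-yl)oxiran-2-yl]methanol F10.
   - TBDPSCl and imidazole give its tert-butyldiphenylsilyl ether F11.
   - Allylmagnesium bromide with CuI (10 mol %) in THF at −30 °C opens the epoxide at C6 with inversion and gives (2S,3S)-1-[(tert-butyldiphenylsilyl)oxy]-2,6-dimethyl-3-(prop-2-en-1-yl)hept-6-en-2-ol F12.
   - Et3SiOTf and 2,6-lutidine give its triethylsilyl ether F13.
   - Ring-closing metathesis of F13 with the second-generation Grubbs catalyst (CH2Cl2, 40 °C) gives 14.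

Further compounds
F1 | step 23 | racemic ethyl cis-3-bromo-2,2-dimethyl-6-methylidenecyclohexane-1-carboxylate | C=C1CC[C@H](Br)C(C)(C)[C@@H]1C(=O)OCC.C=C1CC[C@@H](Br)C(C)(C)[C@H]1C(=O)OCC
F2 | step 23 | racemic cis-(3-bromo-2,2-dimethyl-6-methylidenecyclohexyl)methanol | C=C1CC[C@H](Br)C(C)(C)[C@@H]1CO.C=C1CC[C@@H](Br)C(C)(C)[C@H]1CO
F3 | step 23 | [(1R,3S)-3-bromo-2,2-dimethyl-6-methylidenecyclohexyl]methyl (2S)-2-methoxy-2-phenylacetate | C=C1CC[C@H](Br)C(C)(C)[C@@H]1COC(=O)[C@@H](OC)c1ccccc1
F4 | step 23 | [(1S,3R)-3-bromo-2,2-dimethyl-6-methylidenecyclohexyl]methyl (2S)-2-methoxy-2-phenylacetate | C=C1CC[C@@H](Br)C(C)(C)[C@H]1COC(=O)[C@@H](OC)c1ccccc1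
F5 | step 13 | trimethylsilyl ether of 17 (C3–O silylated) | CC(C)(C)[Si](OC[C@@](C)(O[Si](CC)(CC)CC)[C@H]1CC[C@@](C)(O[Si](C)(C)C)[C@H](OS(=O)(=O)CCl)C1)(c1ccccc1)c1ccccc1
F6 | step 13 | trimethylsilyl ether of 18 (C3–O silylated) | CC(C)(C)[Si](OC[C@@](C)(O[Si](CC)(CC)CC)[C@H]1CC[C@@](C)(O[Si](C)(C)C)[C@@H](Br)C1)(c1ccccc1)c1ccccc1
F7 | step 8 | 4-methylpent-4-enal | CC(=C)CCC=O
F8 | step 8 | ethyl (2Z)-2,6-dimethylhepta-2,6-dienoate | CCOC(=O)/C(C)=C\CCC(C)=C
F9 | step 8 | (2Z)-2,6-dimethylhepta-2,6-dien-1-ol | OC/C(C)=C\CCC(C)=C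
F10 | step 8 | [(2R,3S)-2-methyl-3-(3-methylbut-3-en-1-yl)oxiran-2-yl]methanol | OC[C@@]1(C)O[C@H]1CCC(C)=C
F11 | step 8 | tert-butyl{[(2R,3S)-2-methyl-3-(3-methylbut-3-en-1-yl)oxiran-2-yl]methoxy}diphenylsilane | CC(C)(C)[Si](OC[C@@]1(C)O[C@H]1CCC(C)=C)(c1ccccc1)c1ccccc1
F12 | step 8 | (2S,3S)-1-[(tert-butyldiphenylsilyl)oxy]-2,6-dimethyl-3-(prop-2-en-1-yl)hept-6-en-2-ol | CC(C)(C)[Si](OC[C@@](C)(O)[C@H](CC=C)CCC(C)=C)(c1ccccc1)c1ccccc1
F13 | step 8 | triethylsilyl ether of F12 | CC(C)(C)[Si](OC[C@@](C)(O[Si](CC)(CC)CC)[C@H](CC=C)CCC(C)=C)(c1ccccc1)c1ccccc1
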